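**Plan**

- Retrosynthesis: after removal of three MOM ethers, the pyran ring is cut at the aryl ether bond O1–C8a, the chalcone at its Cα=Cβ bond, and the side chain at C4–C4a. This leads to an (S)-alkynediol (from geranyl acetate), an iodo fluoro acetophenone (from 2-fluoro-1,4-dimethoxybenzene) and a protected 4-hydroxybenzaldehyde.
- Enabling feature: in the benzene ring of the chromene, C8a (the carbon bonded to O1 of the pyran ring) is para to C6, which carries the chalcone carbonyl. A fluoride at C8a is therefore activated for addition–elimination, and the enone carbonyl has no enolizable hydrogen that base could remove to cancel this activation.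
- Forward: the chain is joined to the arene at C4–C4a by Sonogashira coupling, the alkyne is reduced to the Z-alkene, the enone is built by aldol condensation, and the pyran ring, the only ring made, closes last at O1–C8a.
- Stereochemistry: C2 is set as (S) by Sharpless asymmetric epoxidation with L-(+)-diethyl tartrate and its C–O bond is never broken afterwards. The Z-alkene comes from syn semihydrogenation and the E-enone from the condensation.

Key step: step 14

Remark: locants (O1, C2–C8a) are those of the 2H-chromene core of the target; epoxide 2 is made as a racemate on purpose, since its stereocentre disappears in step 2.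

**Route**

Step 1
Reactants: 1 geranyl acetate
Product: 2 (E)-5-(3,3-dimethyloxiran-2-yl)-3-methylpent-2-en-1-yl acetate (6,7-epoxygeranyl acetate, racemic at the oxirane carbon)
Conditions: mCPBA (1.05 equiv), NaHCO3, CH2Cl2, 0 °C
Reagents that add atoms: meta-chloroperoxybenzoic acid, O=C(OO)c1cccc(Cl)c1
Why: Prilezhaev epoxidation by the electrophilic peracid should pick the electron-rich 6,7-alkene over the 2,3-alkene, which the allylic acetate deactivates; the new stereocentre is left racemic because it becomes a CH2 group in step 2.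

Step 2
Reactants: 2 6,7-epoxygeranyl acetate
Product: 3 (2E)-3,7-dimethyloct-2-ene-1,7-diol
Conditions: LiAlH4 (2 equiv), THF, 0 °C → reflux; then H2O, aq. NaOH
Reagents that add atoms: none
Why: Hydride reduction with LiAlH4 opens the trisubstituted epoxide at its less substituted carbon to leave the tertiary alcohol and reduces the acetate to the primary allylic alcohol in the same operation, while the isolated trisubstituted alkene is inert to hydride.

Step 3
Reactants: 3 (2E)-3,7-dimethyloct-2-ene-1,7-diol
Product: 4 (2S,3S)-2,3-epoxy-3,7-dimethyloctane-1,7-diol, i.e. 5-[(2S,3S)-3-(hydroxymethyl)-2-methyloxiran-2-yl]-2-methylpentan-2-ol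
Conditions: Ti(OiPr)4 (10 mol%), L-(+)-diethyl tartrate (12 mol%), t-BuOOH (2 equiv), 4 Å molecular sieves, CH2Cl2, −20 °C
Reagents that add atoms: tert-butyl hydroperoxide, CC(C)(C)OO
Why: Sharpless asymmetric epoxidation: the titanium tartrate complex binds the primary allylic hydroxyl and delivers the peroxide oxygen to one face of the E-alkene, which with L-(+)-diethyl tartrate sets C2 and C3 as (2S,3S), the same sense as for geraniol, and the remote tertiary hydroxyl is not allylic and directs nothing.

Step 4
Reactants: 4 (2S,3S)-2,3-epoxy-3,7-dimethyloctane-1,7-diol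
Product: 5 (2R,3S)-1-chloro-2,3-epoxy-3,7-dimethyloctan-7-ol, i.e. 5-[(2S,3R)-3-(chloromethyl)-2-methyloxiran-2-yl]-2-methylpentan-2-ol
Conditions: PPh3 (1.2 equiv), CCl4, NaHCO3, reflux
Reagents that add atoms: carbon tetrachloride, ClC(Cl)(Cl)Cl
Why: Appel chlorination converts only the primary alcohol, because the phosphonium intermediate is displaced by chloride in an SN2 step that the tertiary alcohol cannot undergo, and the bicarbonate buffer keeps the epoxide closed; the C2 descriptor changes from S to R through CIP priority alone, no bond at C2 or C3 being touched.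

Step 5
Reactants: 5 (2R,3S)-1-chloro-2,3-epoxy-3,7-dimethyloctan-7-ol
Product: 7 (S)-3,7-dimethyloct-1-yne-3,7-diol, via chlorovinyl diol 6 (not isolated)
Conditions: n-BuLi (4.2 equiv), THF, −40 °C → 0 °C; then H2O
Reagents that add atoms: none
Why: Base-induced double elimination of a 2,3-epoxy chloride to a propargylic alcohol: after the hydroxyl is deprotonated, lithiation next to chlorine opens the epoxide to the alkoxide of chlorovinyl carbinol 6 and loss of HCl then gives the alkyne, and because the C3–O bond is never broken the epoxide configuration is kept as the (S) tertiary carbinol.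

Step 6
Reactants: 8 2-fluoro-1,4-dimethoxybenzene
Product: 10 1-(4-fluoro-2-hydroxy-5-methoxyphenyl)ethanone, via dimethoxy ketone 9 (not isolated)
Conditions: AcCl (1.2 equiv), AlCl3 (3 equiv), CH2Cl2, 0 °C → reflux; then ice, aq. HCl
Reagents that add atoms: acetyl chloride, CC(Cl)=O
Why: Friedel–Crafts acylation should occur at the position ortho to a methoxy group and para to fluorine (the alternatives are meta to fluorine or crowded between fluorine and methoxy), and the excess AlCl3 then removes the methyl group of the ether that is chelated to the new carbonyl.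

Step 7
Reactants: 10 1-(4-fluoro-2-hydroxy-5-methoxyphenyl)ethanone
Product: 11 1-(4-fluoro-2-hydroxy-3-iodo-5-methoxyphenyl)ethanone
Conditions: N-iodosuccinimide (1.05 equiv), TsOH·H2O (10 mol%), MeCN, rt, dark
Reagents that add atoms: N-iodosuccinimide, O=C1CCC(=O)N1I
Why: Electrophilic aromatic iodination is steered by the phenol to its only free ortho position, between hydroxyl and fluorine and meta to the deactivating acetyl group, the para position being blocked by the methoxy group.

Step 8
Reactants: 11 1-(4-fluoro-2-hydroxy-3-iodo-5-methoxyphenyl)ethanone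
Product: 12 1-(4-fluoro-2,5-dihydroxy-3-iodophenyl)ethanone
Conditions: BBr3 (3 equiv), CH2Cl2, −78 °C → rt; then H2O
Reagents that add atoms: none
Why: Lewis-acid ether cleavage with BBr3 removes the remaining aryl methyl ether, and the aryl fluoride, aryl iodide and ketone are inert to it at these temperatures.

Step 9
Reactants: 12 1-(4-fluoro-2,5-dihydroxy-3-iodophenyl)ethanone
Product: 13 1-[4-fluoro-3-iodo-2,5-bis(methoxymethoxy)phenyl]ethanone
Conditions: NaH (2.2 equiv), MOMCl (2.5 equiv), DMF, 0 °C → rt
Reagents that add atoms: chloromethyl methyl ether, COCCl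
Why: Williamson-type O-alkylation of the two sodium phenoxides with the reactive chloromethyl ether protects both hydroxyls, including the hindered chelated one, and the base is limited to what the phenols need so that the methyl ketone is not enolized.

Step 10
Reactants: 13 1-[4-fluoro-3-iodo-2,5-bis(methoxymethoxy)phenyl]ethanone; 7 (S)-3,7-dimethyloct-1-yne-3,7-diol
Product: 14 1-[3-[(3S)-3,7-dihydroxy-3,7-dimethyloct-1-yn-1-yl]-4-fluoro-2,5-bis(methoxymethoxy)phenyl]ethanone
Conditions: Pd(PPh3)2Cl2 (3 mol%), CuI (5 mol%), Et3N, THF, 45 °C, argon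
Reagents that add atoms: none
Why: Sonogashira coupling forms the C4–C4a bond at the aryl iodide, which undergoes oxidative addition far faster than the aryl fluoride, and the free tertiary hydroxyls, ketone and MOM ethers are tolerated under the amine conditions, the stereocentre of 7 not being involved.

Step 11
Reactants: 14 1-[3-[(3S)-3,7-dihydroxy-3,7-dimethyloct-1-yn-1-yl]-4-fluoro-2,5-bis(methoxymethoxy)phenyl]ethanone
Product: 15 1-[3-[(1Z,3S)-3,7-dihydroxy-3,7-dimethyloct-1-en-1-yl]-4-fluoro-2,5-bis(methoxymethoxy)phenyl]ethanone
Conditions: H2 (1 atm), Pd/CaCO3 poisoned with Pb(OAc)2, quinoline, EtOAc, rt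
Reagents that add atoms: none
Why: Semihydrogenation over lead-poisoned palladium (Lindlar reduction) adds H2 syn on the catalyst surface and stops at the alkene, which gives the Z geometry needed to bring the C2 hydroxyl next to C8a, and the quinoline-moderated catalyst should leave the aryl fluoride and ketone alone.

Step 12
Reactants: 16 4-hydroxybenzaldehyde
Product: 17 4-(methoxymethoxy)benzaldehyde
Conditions: MOMCl (1.3 equiv), iPr2NEt (1.6 equiv), CH2Cl2, 0 °C → rt
Reagents that add atoms: chloromethyl methyl ether, COCCl
Why: Base-mediated O-alkylation of the phenol gives the MOM ether, which keeps the aldehyde electrophilic in step 13 (a phenoxide would deactivate it) and keeps a phenoxide out of the enone in step 14.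

Step 13
Reactants: 15 1-[3-[(1Z,3S)-3,7-dihydroxy-3,7-dimethyloct-1-en-1-yl]-4-fluoro-2,5-bis(methoxymethoxy)phenyl]ethanone; 17 4-(methoxymethoxy)benzaldehyde
Product: 18 (E)-1-[3-[(1Z,3S)-3,7-dihydroxy-3,7-dimethyloct-1-en-1-yl]-4-fluoro-2,5-bis(methoxymethoxy)phenyl]-3-[4-(methoxymethoxy)phenyl]prop-2-en-1-one
Conditions: KOH (50% aq., excess), EtOH, 0 °C → rt
Reagents that add atoms: none
Why: Claisen–Schmidt condensation of the methyl ketone with the non-enolizable aldehyde gives the E-enone by aldol addition and E1cB dehydration under thermodynamic control, while the protic medium keeps the tertiary hydroxyls protonated and the crowded C8a fluoride should outlast the hydroxide and ethoxide present.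

Step 14
Reactants: 18 fluoro chalcone with the (1Z,3S)-3,7-dihydroxy-3,7-dimethyloct-1-enyl chain
Product: 19 (E)-1-[(2S)-2-(4-hydroxy-4-methylpentyl)-5,8-bis(methoxymethoxy)-2-methyl-2H-chromen-6-yl]-3-[4-(methoxymethoxy)phenyl]prop-2-en-1-one
Conditions: KN(SiMe3)2 (2.2 equiv), 18-crown-6 (2.2 equiv), THF, −78 °C → rt; then aq. NH4Cl
Reagents that add atoms: none
Why: Deprotonation of both tertiary hydroxyls at −78 °C uses up the amide base before it can touch the enone; on warming, the C2 alkoxide adds to C8a, ipso to fluorine, to give a Meisenheimer anion whose charge sits on C8, C4a and C6 and is drawn from C6 into the chalcone carbonyl, and irreversible loss of fluoride then forms the O1–C8a bond (addition–elimination, SNAr). The closest known reaction type is the intramolecular SNAr etherification of aryl fluorides that carry a para acyl group, used to make chromans and related benzo-fused cyclic ethers; here the nucleophile is a tertiary alkoxide and the carbon attacked has two ortho neighbours, which is why a crown-ether-separated potassium alkoxide is used. The 2H-pyran ring closes in a six-membered 6-exo-trig mode (ipso attack on the C8a=C8 bond of the arene), the Z geometry of the C3=C4 alkene holding the oxygen within bonding distance of C8a. No stereocentre is formed, and because the C2–O bond is not broken the (S) configuration from step 3 passes unchanged into 19. The step needs three selectivities: between the two alkoxides, secured by ring size, since the distal one could only close a ten-membered ring; substitution over conjugate addition, secured because alkoxide addition to the enone is reversible and intermolecular while fluoride loss is intramolecular and irreversible; and no loss of activation, secured because the ketone has no enolizable hydrogen and all three phenols are capped as MOM ethers.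

Step 15
Reactants: 19 tris-MOM chromene chalcone
Product: 20 (E)-1-[(2S)-5,8-dihydroxy-2-(4-hydroxy-4-methylpentyl)-2-methyl-2H-chromen-6-yl]-3-(4-hydroxyphenyl)prop-2-en-1-one (CNP0322520.1)
Conditions: HCl (3 M aq.), MeOH/THF, rt → 40 °C
Reagents that add atoms: none
Why: Acid-catalysed acetal exchange with methanol removes the three MOM groups as dimethoxymethane under conditions mild enough for the tertiary alcohol, the 2H-chromene and the chalcone, and C2 is not touched.

**Compound list**

1 | geranyl acetate | CC(C)=CCC/C(C)=C/COC(C)=O | starting material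
2 | (E)-5-(3,3-dimethyloxiran-2-yl)-3-methylpent-2-en-1-yl acetate (racemic at the oxirane carbon) | CC1(C)OC1CC/C(C)=C/COC(C)=O | intermediate
3 | (2E)-3,7-dimethyloct-2-ene-1,7-diol | CC(C)(O)CCC/C(C)=C/CO | intermediate
4 | (2S,3S)-2,3-epoxy-3,7-dimethyloctane-1,7-diol | CC(C)(O)CCC[C@]1(C)O[C@H]1CO | intermediate
5 | (2R,3S)-1-chloro-2,3-epoxy-3,7-dimethyloctan-7-ol | CC(C)(O)CCC[C@]1(C)O[C@H]1CCl | intermediate
6 | (1E,3S)-1-chloro-3,7-dimethyloct-1-ene-3,7-diol (E geometry expected; formed in the flask as its lithium alkoxide, not isolated) | CC(C)(O)CCC[C@@](O)(C)/C=C/Cl | intermediate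
7 | (S)-3,7-dimethyloct-1-yne-3,7-diol | CC(C)(O)CCC[C@@](O)(C)C#C | intermediate
8 | 2-fluoro-1,4-dimethoxybenzene | COc1ccc(OC)c(F)c1 | starting material
9 | 1-(4-fluoro-2,5-dimethoxyphenyl)ethanone (formed in the flask, not isolated) | CC(=O)c1cc(OC)c(F)cc1OC | intermediate
10 | 1-(4-fluoro-2-hydroxy-5-methoxyphenyl)ethanone | CC(=O)c1cc(OC)c(F)cc1O | intermediate
11 | 1-(4-fluoro-2-hydroxy-3-iodo-5-methoxyphenyl)ethanone | CC(=O)c1cc(OC)c(F)c(I)c1O | intermediate
12 | 1-(4-fluoro-2,5-dihydroxy-3-iodophenyl)ethanone | CC(=O)c1cc(O)c(F)c(I)c1O | intermediate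
13 | 1-[4-fluoro-3-iodo-2,5-bis(methoxymethoxy)phenyl]ethanone | CC(=O)c1cc(OCOC)c(F)c(I)c1OCOC | intermediate
14 | 1-[3-[(3S)-3,7-dihydroxy-3,7-dimethyloct-1-yn-1-yl]-4-fluoro-2,5-bis(methoxymethoxy)phenyl]ethanone | CC(C)(O)CCC[C@@](O)(C)C#Cc1c(F)c(OCOC)cc(C(C)=O)c1OCOC | intermediate
15 | 1-[3-[(1Z,3S)-3,7-dihydroxy-3,7-dimethyloct-1-en-1-yl]-4-fluoro-2,5-bis(methoxymethoxy)phenyl]ethanone | CC(C)(O)CCC[C@@](O)(C)/C=C\c1c(F)c(OCOC)cc(C(C)=O)c1OCOC | intermediate
16 | 4-hydroxybenzaldehyde | O=Cc1ccc(O)cc1 | starting material
17 | 4-(methoxymethoxy)benzaldehyde | COCOc1ccc(C=O)cc1 | intermediate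
18 | (E)-1-[3-[(1Z,3S)-3,7-dihydroxy-3,7-dimethyloct-1-en-1-yl]-4-fluoro-2,5-bis(methoxymethoxy)phenyl]-3-[4-(methoxymethoxy)phenyl]prop-2-en-1-one | CC(C)(O)CCC[C@@](O)(C)/C=C\c1c(F)c(OCOC)cc(C(=O)/C=C/c2ccc(OCOC)cc2)c1OCOC | intermediate
19 | (E)-1-[(2S)-2-(4-hydroxy-4-methylpentyl)-5,8-bis(methoxymethoxy)-2-methyl-2H-chromen-6-yl]-3-[4-(methoxymethoxy)phenyl]prop-2-en-1-one | CC(C)(O)CCC[C@@]1(C)C=Cc2c(OCOC)c(C(=O)/C=C/c3ccc(OCOC)cc3)cc(OCOC)c2O1 | intermediate
20 | (E)-1-[(2S)-5,8-dihydroxy-2-(4-hydroxy-4-methylpentyl)-2-methyl-2H-chromen-6-yl]-3-(4-hydroxyphenyl)prop-2-en-1-one | CC(C)(O)CCC[C@@]1(C)C=Cc2c(O)c(C(=O)/C=C/c3ccc(O)cc3)cc(O)c2O1 | target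

**Step count**

Total: 15 steps. Longest linear sequence: 10 steps from geranyl acetate (steps 1–5, 10, 11, 13, 14, 15). The arene branch (steps 6–9) and the aldehyde (step 12) feed in at steps 10 and 13.

**Steps most likely to fail, with fallbacks**

Step 14. The ipso attack at C8a may be too slow, because this carbon is flanked by two ortho substituents and receives electron density from the C8 oxygen. Reversible alkoxide addition to the enone, retro-aldol cleavage or Z-to-E isomerization of the styrenyl alkene could then take over.

The fallback replaces electronic activation by palladium catalysis: an intramolecular C–O coupling of an aryl bromide with the tertiary alcohol (Buchwald–Hartwig-type etherification). A tertiary alkoxide on palladium has no hydrogen for β-hydride elimination. The fallback sets out from alkynediol 7 and commercially available 2-bromo-1,4-dimethoxybenzene (COc1ccc(OC)c(Br)c1) and comes back at 19. The bromoarene is taken through the chemistry of steps 6–11. AcCl/AlCl3 should give 1-(4-bromo-2-hydroxy-5-methoxyphenyl)ethanone F2 by way of the dimethoxy ketone 1-(4-bromo-2,5-dimethoxyphenyl)ethanone F1, which is not isolated. Iodination with N-iodosuccinimide then gives 1-(4-bromo-2-hydroxy-3-iodo-5-methoxyphenyl)ethanone F3, BBr3 gives 1-(4-bromo-2,5-dihydroxy-3-iodophenyl)ethanone F4, and NaH/MOMCl gives 1-[4-bromo-3-iodo-2,5-bis(methoxymethoxy)phenyl]ethanone F5. Sonogashira coupling with 7 at room temperature, selective for the C–I bond, gives the bromo alkynyl ketone F6, and semihydrogenation over Pd/CaCO3 poisoned with Pb(OAc)2 gives the bromo (Z)-alkenyl ketone F7. Treatment of F7 with Pd(OAc)2, 2-(di-tert-butylphosphino)-1,1'-binaphthyl and Cs2CO3 in toluene at 70 °C should close the pyran ring at the methyl ketone stage, which the weak carbonate base tolerates, to give the chromene methyl ketone F8. Claisen–Schmidt condensation of F8 with 17 (KOH, EtOH) then gives 19.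

Step 13. Once the enone has formed, ethoxide or hydroxide may displace the now activated fluoride, or the condensation may stall through retro-aldol equilibration.

The fallback separates aldol addition from dehydration and avoids a nucleophilic protic base. It sets out from 15 and 17 and comes back at 18. LiN(SiMe3)2 (3.3 equiv) in THF at −78 °C forms the lithium enolate beside the two lithium alkoxides, and addition of 17 gives the β-hydroxy ketone F9 as a mixture of epimers at the new carbinol carbon. MsCl (1.1 equiv) and excess Et3N in CH2Cl2 at 0 °C → rt sulfonylate only the secondary hydroxyl, and the mesylate F10, not isolated, loses methanesulfonate by E1cB elimination to give 18.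

Step 11. The hydrogenation may run on to the saturated chain, stop short of full conversion at the crowded aryl alkyne, or isomerize the Z-alkene on the catalyst.

The fallback fixes the Z geometry before the C4–C4a bond is made and also bypasses step 10. It sets out from 7 and 13 and comes back at 15. Rhodium-catalysed trans-hydroboration of the terminal alkyne 7 ([Rh(cod)Cl]2, P(iPr)3, Et3N, pinacolborane, cyclohexane, rt) should give the (Z)-alkenyl pinacolboronate F11; the hydroxyls are borylated in passing and freed on work-up. Suzuki–Miyaura coupling of F11 with 13 (Pd(dppf)Cl2, K3PO4, dioxane/H2O, 60 °C) keeps the alkene geometry and gives 15.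

**Further compounds**

F1 | step 14 | 1-(4-bromo-2,5-dimethoxyphenyl)ethanone (not isolated) | CC(=O)c1cc(OC)c(Br)cc1OC
F2 | step 14 | 1-(4-bromo-2-hydroxy-5-methoxyphenyl)ethanone | CC(=O)c1cc(OC)c(Br)cc1O
F3 | step 14 | 1-(4-bromo-2-hydroxy-3-iodo-5-methoxyphenyl)ethanone | CC(=O)c1cc(OC)c(Br)c(I)c1O
F4 | step 14 | 1-(4-bromo-2,5-dihydroxy-3-iodophenyl)ethanone | CC(=O)c1cc(O)c(Br)c(I)c1O
F5 | step 14 | 1-[4-bromo-3-iodo-2,5-bis(methoxymethoxy)phenyl]ethanone | CC(=O)c1cc(OCOC)c(Br)c(I)c1OCOC
F6 | step 14 | 1-[4-bromo-3-[(3S)-3,7-dihydroxy-3,7-dimethyloct-1-yn-1-yl]-2,5-bis(methoxymethoxy)phenyl]ethanone | CC(C)(O)CCC[C@@](O)(C)C#Cc1c(Br)c(OCOC)cc(C(C)=O)c1OCOC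
F7 | step 14 | 1-[4-bromo-3-[(1Z,3S)-3,7-dihydroxy-3,7-dimethyloct-1-en-1-yl]-2,5-bis(methoxymethoxy)phenyl]ethanone | CC(C)(O)CCC[C@@](O)(C)/C=C\c1c(Br)c(OCOC)cc(C(C)=O)c1OCOC
F8 | step 14 | 1-[(2S)-2-(4-hydroxy-4-methylpentyl)-5,8-bis(methoxymethoxy)-2-methyl-2H-chromen-6-yl]ethanone | CC(C)(O)CCC[C@@]1(C)C=Cc2c(OCOC)c(C(C)=O)cc(OCOC)c2O1
F9 | step 13 | 1-[3-[(1Z,3S)-3,7-dihydroxy-3,7-dimethyloct-1-en-1-yl]-4-fluoro-2,5-bis(methoxymethoxy)phenyl]-3-hydroxy-3-[4-(methoxymethoxy)phenyl]propan-1-one (both epimers at the new carbinol carbon) | CC(C)(O)CCC[C@@](O)(C)/C=C\c1c(F)c(OCOC)cc(C(=O)CC(O)c2ccc(OCOC)cc2)c1OCOC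
F10 | step 13 | methanesulfonate of F9 at the secondary hydroxyl (both epimers, not isolated) | CC(C)(O)CCC[C@@](O)(C)/C=C\c1c(F)c(OCOC)cc(C(=O)CC(OS(C)(=O)=O)c2ccc(OCOC)cc2)c1OCOC
F11 | step 11 | (1Z,3S)-3,7-dimethyl-1-(4,4,5,5-tetramethyl-1,3,2-dioxaborolan-2-yl)oct-1-ene-3,7-diol | CC(C)(O)CCC[C@@](O)(C)/C=C\B1OC(C)(C)C(C)(C)O1
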